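A millimole of impurity takes a millimole of free catalyst out of the round, if the flask gives it time, and this bench rule is what I test here.

    coupling partner + free catalyst ⇌ catalyst intermediate A (K1 = 8.1 /M, k1 = 6.5 /M/h)
    catalyst intermediate A ⇌ catalyst intermediate B (K2 = 0.61, k2 = 25 /h)
    catalyst intermediate B → by-product + catalyst intermediate C (k3 = 1.2 /h)
    substrate + catalyst intermediate C → catalyst intermediate D (k4 = 340 /M/h)
    catalyst intermediate D → free catalyst + product (k5 = 68 /h)
    free catalyst + impurity → spent catalyst (k6 = 180 /M/h)

substrate 0.050 M; coupling partner 1.10 equiv; free catalyst 5 mol%; impurity 1.6 mM

* the form that holds most of the catalyst when 20% of the substrate are converted (catalyst intermediate A / catalyst intermediate C / spent catalyst / free catalyst / catalyst intermediate B / catalyst intermediate D)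
* its share of the catalyst then
* apparent order in coupling partner when 20% of the substrate are converted (percent change of the rate of making product for one percent more coupling partner charged)
* factor on the rate of making product when 20% of the substrate are converted if free catalyst is charged twice over

The rule simply subtracts. The flask holds 2.50 mM of catalyst and 1.6 mM of impurity, so what stays at work is the live catalyst, the charge less the impurity: 0.900 mM. The impurity's share of the charge is 64.0%, and that is below the whole charge, so the subtraction leaves something.

The border of the rule is the impurity still standing when I look. Free catalyst is a reactant both in the killing step and in the entry into the round, so in the ratio of those two rates it cancels. Integrating that ratio, the logarithm of the impurity's fall equals the catalyst entries made, divided by the entry constant times the partner over the killing constant. With the partner as charged, that divisor is 1.99 mM. Each product needs at least one entry and the partner stays at or below its charge, so converting 10.0 mM of substrate means at least 5.03 factors of e. That leaves at most 0.654% of the impurity at the look. No catalyst amount stands in this ratio; at a ratio of one it would promise a single factor of e. On this bound I take the rule for this flask and commit to spent catalyst at 64.0%, more than the 36.0% left for the live forms. It is an off-cycle sink, not a resting state. I reckon the order no further.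

The forecast gives spent catalyst at 64%, the same share as mine, with an order of 0.93 in coupling partner and a factor of 3.75 on doubling. Its ground is: “All the impurity is consumed long before then.”

The flask gives spent catalyst at 64.0% after 3.81 d, with an order of 0.93. After 3.00 d the impurity in this flask stands at 0.00662% of its charge. For the flask charged with free catalyst twice over, the subtraction gives 3.40 mM of live catalyst against 0.900 mM, a ratio of 3.78, and the rate of making product at that conversion rises by a factor of 3.75.

Its constants were chosen freely; the result is computed.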